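**Retrosynthetic overview**
1. All atoms of the target come from three purchased compounds: bromoacetal 1 (converted into bromo enol ether 2), 1,13-dibromotridecane 3 and di-tert-butyl squarate 4; the squarate and the enol ether are each used twice, once per chain end.
2. Tether disconnection (two C–C bonds): bis-cyclobutenedione 7 is cut into bis-Grignard reagent 5 (from 3) and two molecules of 4, joined through adduct 6.
3. Side-arm disconnection (two C–C bonds): bis-cyclobutenone 9 is cut into 7 and two molecules of vinyllithium 8 (from 2), which brings the C-methyl/O-methyl pair.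
4. Key disconnection: both benzenoid rings of bis-hydroquinone 10 are traced back at once to the two four-membered rings of 9 (4π ring opening, then 6π ring closure); oxidation (11) and loss of the tert-butyl groups give target 12.
5. Ring order: the two four-membered rings are bought with 4; the two six-membered rings form together in one thermolysis; no other ring is made.

Assumption: the target has no stereocentre and no stereogenic double bond, so it is one achiral compound and needs no enantiocontrol; 1, 3 and 4 are taken as catalogue compounds.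

**Route**

Step 1
Reactants: 1 2-bromo-1,1-dimethoxypropane (racemic)
Product: 2 (Z)-2-bromo-1-methoxyprop-1-ene (Br cis to OMe)
Conditions: Me3SiOTf (1.2 equiv), iPr2NEt (1.5 equiv), CH2Cl2, −20 °C to rt; pentane, filter; fractional distillation
Reagents that add atoms: none
Why: Silyl-triflate-mediated loss of methanol from a dimethyl acetal (Gassman-type acetal-to-enol-ether elimination) goes through the oxocarbenium ion, which the hindered amine deprotonates at C2; the Z isomer is expected to predominate because of the cis preference of the two heteroatoms and is enriched by distillation, and no stereocentre is formed.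

Step 2
Reactants: 3 1,13-dibromotridecane (one molecule); 4 di-tert-butyl squarate (3,4-di-tert-butoxycyclobut-3-ene-1,2-dione; two molecules, one for each chain end)
Product: 7 4,4'-(tridecane-1,13-diyl)bis(3-tert-butoxycyclobut-3-ene-1,2-dione), via bis-Grignard reagent 5 (not isolated), via bis(bromomagnesium alkoxide) adduct 6 (not isolated)
Conditions: 3 (1.0 equiv), Mg (4 equiv), cat. I2, THF, 40 °C; cannulate into 4 (2.6 equiv), THF, −78 °C; (CF3CO)2O (3 equiv), −78 to 0 °C; aq NaHCO3
Reagents that add atoms: di-tert-butyl squarate (the second molecule of compound 4), CC(C)(C)OC1=C(OC(C)(C)C)C(=O)C1=O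
Why: Magnesium insertion at both C–Br bonds gives the bis-Grignard reagent, each end of which adds 1,2 to one carbonyl of its own molecule of squarate (two molecules of 4 per molecule of 3), and anhydride-induced ionisation of each carbinol with loss of one tert-butyl group (squarate addition/1,3-carbonyl transposition) gives the 3-alkyl-4-alkoxycyclobutenedione at both ends; the carbinol centres of 6 disappear in the rearrangement.

Step 3
Reactants: 7 4,4'-(tridecane-1,13-diyl)bis(3-tert-butoxycyclobut-3-ene-1,2-dione) (one molecule); 2 (Z)-2-bromo-1-methoxyprop-1-ene (two molecules, one for each four-membered ring)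
Product: 12 3,3'-(tridecane-1,13-diyl)bis(2-hydroxy-5-methoxy-6-methylcyclohexa-2,5-diene-1,4-dione) (the target), via vinyllithium 8 (not isolated), via bis-cyclobutenone diol 9 (not isolated), via bis-hydroquinone 10 (not isolated), via bis(tert-butoxyquinone) 11 (not isolated)
Conditions: 2 (2.6 equiv), tBuLi (5.2 equiv), Et2O/THF, −78 °C; add 7 (1.0 equiv), −78 °C, 1 h; H2O quench, pH 7 buffer wash; crude in degassed PhMe (0.01 M), 110 °C, 2 h; Ag2O (4 equiv), rt; filter, concentrate; CF3CO2H/CH2Cl2 1:4, 0 °C to rt
Reagents that add atoms: (Z)-2-bromo-1-methoxyprop-1-ene (the second molecule of compound 2), C/C(Br)=C/OC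
Why: Bromine–lithium exchange with retention gives a vinyllithium with Li cis to OMe (chelated, no anti β-elimination), one molecule of which adds to the more electrophilic, non-vinylogous-ester carbonyl of each ring, after which heating triggers in both halves a torquoselective 4π ring opening (OH outward, alkenyl inward) to a dienylketene, 6π electrocyclisation and tautomerisation (two-fold Moore ring expansion), so both six-membered rings form in one operation with the substitution pattern fixed by the addition regiochemistry; Ag2O then dehydrogenates the hydroquinones and acid removes the tert-butyl groups, while the carbinol centres and alkene geometry of 9 are erased on aromatisation and the target has no stereocentre.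

**Compound list**
1 | 2-bromo-1,1-dimethoxypropane (racemic) | CC(Br)C(OC)OC | starting material
2 | (Z)-2-bromo-1-methoxyprop-1-ene | C/C(Br)=C/OC | intermediate
3 | 1,13-dibromotridecane | BrCCCCCCCCCCCCCBr | starting material
4 | di-tert-butyl squarate (3,4-di-tert-butoxycyclobut-3-ene-1,2-dione) | CC(C)(C)OC1=C(OC(C)(C)C)C(=O)C1=O | starting material
5 | tridecane-1,13-diylbis(magnesium bromide) | Br[Mg]CCCCCCCCCCCCC[Mg]Br | intermediate
6 | bis(bromomagnesium alkoxide) of 4,4'-(tridecane-1,13-diyl)bis(2,3-di-tert-butoxy-4-hydroxycyclobut-2-en-1-one), mixture of diastereomers | CC(C)(C)OC1=C(OC(C)(C)C)C(O[Mg]Br)(CCCCCCCCCCCCCC2(O[Mg]Br)C(OC(C)(C)C)=C(OC(C)(C)C)C2=O)C1=O | intermediate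
7 | 4,4'-(tridecane-1,13-diyl)bis(3-tert-butoxycyclobut-3-ene-1,2-dione) | CC(C)(C)OC1=C(CCCCCCCCCCCCCC2=C(OC(C)(C)C)C(=O)C2=O)C(=O)C1=O | intermediate
8 | (E)-(1-methoxyprop-1-en-2-yl)lithium (Li cis to OMe; same geometry as 2, descriptor changes with priority) | C/C([Li])=C/OC | intermediate
9 | 2,2'-(tridecane-1,13-diyl)bis{3-tert-butoxy-4-hydroxy-4-[(Z)-1-methoxyprop-1-en-2-yl]cyclobut-2-en-1-one}, mixture of diastereomers at the two carbinol carbons | CO/C=C(C)\C1(O)C(OC(C)(C)C)=C(CCCCCCCCCCCCCC2=C(OC(C)(C)C)C(O)(/C(C)=C\OC)C2=O)C1=O | intermediate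
10 | 3,3'-(tridecane-1,13-diyl)bis(2-tert-butoxy-5-methoxy-6-methylbenzene-1,4-diol) | COc1c(C)c(O)c(OC(C)(C)C)c(CCCCCCCCCCCCCc2c(OC(C)(C)C)c(O)c(C)c(OC)c2O)c1O | intermediate
11 | 3,3'-(tridecane-1,13-diyl)bis(2-tert-butoxy-5-methoxy-6-methylcyclohexa-2,5-diene-1,4-dione) | COC1=C(C)C(=O)C(OC(C)(C)C)=C(CCCCCCCCCCCCCC2=C(OC(C)(C)C)C(=O)C(C)=C(OC)C2=O)C1=O | intermediate
12 | 3,3'-(tridecane-1,13-diyl)bis(2-hydroxy-5-methoxy-6-methylcyclohexa-2,5-diene-1,4-dione), achiral | COC1=C(C)C(=O)C(O)=C(CCCCCCCCCCCCCC2=C(O)C(=O)C(C)=C(OC)C2=O)C1=O | target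

**Totals**
Total step count: 3. Longest linear sequence: 2 steps (3 → 7 → 12, or 1 → 2 → 12).

**Steps most likely to fail, with fallbacks**

Step 3. Vinyllithium 8 can lose LiOMe, and any E isomer left in 2 gives propyne at once. Two additions, two ring expansions, two oxidations and two deprotections must also all succeed in one telescoped operation. The fallback sets out from 7 and comes back at 11. Commercial isopropenylmagnesium bromide, CH2=C(CH3)MgBr, has no β-leaving group; added in THF at −78 °C (2.6 equiv, NH4Cl quench) it gives the bis(isopropenyl carbinol) F1. The same thermolysis (PhMe, 110 °C) gives the methoxy-free bis-hydroquinone F2, and Ag2O gives the 5-unsubstituted bis-quinone F3. Nucleophilic epoxidation (tBuOOH, DBU, THF, 0 °C) attacks only the electron-poor, methyl-bearing double bond and gives the bis-epoxide F4. Excess DBU removes the epoxide C–H next to the carbonyl and opens the ring by E1cB elimination to the bis(hydroxyquinone) F5. MeI/Ag2O in CHCl3 methylates its only free hydroxyl to give 11, which CF3CO2H converts into 12 as at the end of step 3.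

Step 2. Forming a bis-Grignard reagent invites Wurtz coupling, and each end must add only once to its own molecule of squarate. The fallback sets out from 3 and comes back at 7. NaI in acetone gives 1,13-diiodotridecane F6. Iodine–lithium exchange (tBuLi, 4.2 equiv, pentane/Et2O, −78 °C) gives 1,13-dilithiotridecane F7. This is added to 4 (2.6 equiv, THF, −78 °C) to give the dilithium bis-alkoxide adduct F8, and (CF3CO)2O then gives 7.

Step 1. Ionisation of an α-bromo acetal is slow, and the Z/E ratio may be poor. The fallback sets out from 1 and comes back at 2. Acetyl chloride with a trace of SOCl2 (neat, 50 °C) exchanges one methoxy group for chloride to give 2-bromo-1-chloro-1-methoxypropane F9, with methyl acetate distilled off. N,N-Diethylaniline at 90 °C then removes HCl by thermal elimination, and Z-rich 2 is distilled from the anilinium salt.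

**Further compounds**
F1 | step 3 | 2,2'-(tridecane-1,13-diyl)bis[3-tert-butoxy-4-hydroxy-4-(prop-1-en-2-yl)cyclobut-2-en-1-one], mixture of diastereomers | C=C(C)C1(O)C(OC(C)(C)C)=C(CCCCCCCCCCCCCC2=C(OC(C)(C)C)C(O)(C(C)=C)C2=O)C1=O
F2 | step 3 | 3,3'-(tridecane-1,13-diyl)bis(2-tert-butoxy-6-methylbenzene-1,4-diol) | Cc1cc(O)c(CCCCCCCCCCCCCc2c(O)cc(C)c(O)c2OC(C)(C)C)c(OC(C)(C)C)c1O
F3 | step 3 | 3,3'-(tridecane-1,13-diyl)bis(2-tert-butoxy-6-methylcyclohexa-2,5-diene-1,4-dione) | CC1=CC(=O)C(CCCCCCCCCCCCCC2=C(OC(C)(C)C)C(=O)C(C)=CC2=O)=C(OC(C)(C)C)C1=O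
F4 | step 3 | bis(5,6-epoxide) of F3, mixture of diastereomers | CC12OC1C(=O)C(CCCCCCCCCCCCCC1=C(OC(C)(C)C)C(=O)C3(C)OC3C1=O)=C(OC(C)(C)C)C2=O
F5 | step 3 | 3,3'-(tridecane-1,13-diyl)bis(2-tert-butoxy-5-hydroxy-6-methylcyclohexa-2,5-diene-1,4-dione) | OC1=C(C)C(=O)C(OC(C)(C)C)=C(CCCCCCCCCCCCCC2=C(OC(C)(C)C)C(=O)C(C)=C(O)C2=O)C1=O
F6 | step 2 | 1,13-diiodotridecane | ICCCCCCCCCCCCCI
F7 | step 2 | 1,13-dilithiotridecane | [Li]CCCCCCCCCCCCC[Li]
F8 | step 2 | dilithium bis-alkoxide of 4,4'-(tridecane-1,13-diyl)bis(2,3-di-tert-butoxy-4-hydroxycyclobut-2-en-1-one), mixture of diastereomers | CC(C)(C)OC1=C(OC(C)(C)C)C(O[Li])(CCCCCCCCCCCCCC2(O[Li])C(OC(C)(C)C)=C(OC(C)(C)C)C2=O)C1=O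
F9 | step 1 | 2-bromo-1-chloro-1-methoxypropane, mixture of diastereomers | CC(Br)C(Cl)OC
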